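The readings were computed with made-up constants; scatter was added.

I start with a subtraction. Whatever substrate, target (P) and other capture product (Q) don't hold in a reading, I book as side product, O. One side product counts as 2 and holds one target, so:

R = (P + O/2) / Q

R is target formed over other capture product formed.

| flask | substrate | first nucleophile | second nucleophile | remark | time |
|---|---|---|---|---|---|
| summer | 0.50 M | 0.55 M | 0.35 M | the very flask that is asked about, followed so far |  |
| spring | 0.25 M | 0.55 M | 0.35 M | run made earlier |  |
| flask | 0.50 M | 0.550 M | 0.350 M |  | 6.0 h |

- summer (time / min: target / %, other capture product / %, substrate / %): 15.0: 26.0, 22.2, 37.2; 30.0: 34.5, 28.5, 11.7; 50.0: 38.5, 29.7, 2.2; 60.0: 38.6, 30.5, 1.2; 80.0: 38.2, 30.6, 0.2; 90.0: 38.9, 31.5, 0; 120: 37.8, 31.6, 0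
- spring (time / h: target / %, other capture product / %, substrate / %): 0.333: 34.9, 26.2, 27.1; 1.00: 46.8, 33.1, 1.9; 1.50: 47.1, 32.9, 0.4; 2.50: 47.9, 32.0, 0; 4.00: 48.2, 32.2, 0; 5.00: 47.3, 33.0, 0.5; 6.00: 47.7, 33.5, 0

(standard deviation of a reading: 0.5 percentage points)

- ratio of target to other capture product at 15 s
- ratio of target to other capture product at 6.0 h
- which of target and other capture product there is more of at 6.0 h

The summer and spring flasks differ in substrate charge. Over their last 3 readings, P/Q is 1.23 in summer and 1.45 in spring. Yet R reads 1.71 and 1.75. So on these readings the two flasks capture nearly alike and part in the loss. O reads 30.5 % in summer, more than the 19.4 % in spring, because substrate + target goes with the substrate charge. For the summer flask at 6.0 h I take the plateau, 1.23.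

The early ratio is one of rates. I freeze the intermediate (steady state): it is captured as fast as it is made. Both captures draw on that same intermediate, so its concentration cancels. With B and D the concentrations of first and second nucleophile, s a constant, and r the rate of forming target over the rate of forming other capture product:

r = s · B / D

In the summer flask, R climbs from 1.50 at 15.0 min to 1.65 at 30.0 min. Going straight back to zero time:

r₀ = 2·1.50 − 1.65 = 1.35

s = r₀ · D / B = 0.856

I carry s, the selectivity factor: the capture constant of first nucleophile over that of second nucleophile.

The forecast gives 1.3 (1.12 to 1.45) at 15 s, 1.23 (1.19 to 1.27) at 6.0 h, and target ahead, saying “The flask matches the summer run”. For 15 s I take my r₀, 1.35, which stands higher than its value.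

The flask gives 1.26 and 1.25, with target 38.6 % against other capture product 30.8 %.

    substrate → intermediate (k = 0.0586 min⁻¹)
    first nucleophile + intermediate → target (k = 35.1 L mol⁻¹ min⁻¹)
    second nucleophile + intermediate → other capture product (k = 43.7 L mol⁻¹ min⁻¹)
    second nucleophile → decomposed reagent (k = 0.0200 min⁻¹)
    substrate + target → side product (k = 0.105 L mol⁻¹ min⁻¹)

Against that 1.26, s · B / D on this flask stays at 1.35. A neighbouring flask differs in one setting, first nucleophile at 0.22 M. There s · B / D gives 0.538, and the simulation gives 0.504 at 15 s. At 6.0 h that neighbour holds 49.9 % other capture product against 28.4 % target.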